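**Retrosynthetic overview** (elemane numbering; β = face of the C10 methyl group)
1. Target ⇐ acetal hydrolysis and two successive angeloylations (C9 hydroxyl first, C6 hydroxyl after desilylation) of a 9α-hydroxy-8β,12-lactone ⇐ one-pot epoxidation / 5-exo lactonisation of a 2-(cyclohex-2-en-1-yl)acrylic acid (forms O–C8, sets C8 and C9).
2. That acid ⇐ Johnson–Claisen transfer from a C9β allylic alcohol (sets C7, moves the alkene to C8=C9) and α-methylenation; oxirane ⇐ chloromethyl ketone / CBS reduction at the C10 ester (sets C1).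
3. Cyclohexene core ⇐ enantioselective Diels–Alder reaction of (E,E)-1,4-diacetoxybutadiene with methyl (E)-2-methyl-4-oxopent-2-enoate (sets C5, C6, C10 and a temporary C9 centre); ring order: cyclohexene (step 2), oxirane (step 12), γ-lactone (step 13).
4. Enabling feature: on the cyclohexane ring the C7 side chain (C11–C12) is β and the C9 oxygen is α, so the C12 carboxyl sits on the β face 1,3 to C8, anti to an 8α,9α-epoxide.

Key step: step 13

Remark (convention and assumption): ring and side-chain carbons carry the elemane numbering of the target (ring C5–C10, C10 quaternary; C1/C2 oxirane, C3/C4/C15 acrolein unit, C11–C13 lactone unit), α is the face opposite to the C10 methyl group, and the catalyst enantiomer in step 2 is assigned by analogy with the facial model for ketone-bound enones and is the least certain stereochemical assignment of the route.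

## Route

Step 1
Reactants: 1 methyl pyruvate; 2 1-(triphenyl-λ5-phosphanylidene)propan-2-one
Product: 3 methyl (E)-2-methyl-4-oxopent-2-enoate
Conditions: toluene, 80 °C
Reagents that add atoms: none
Why: Wittig olefination of the activated ketone carbonyl of 1 by the stabilised ylide 2 should give mainly the (E)-enoate (acetyl and ester trans); no stereocentre is formed.

Step 2
Reactants: 3 methyl (E)-2-methyl-4-oxopent-2-enoate; 4 (1E,3E)-buta-1,3-diene-1,4-diyl diacetate
Product: 5 methyl 5β-acetyl-6β,9β-diacetoxy-10β-methylcyclohex-7-ene-10α-carboxylate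
Conditions: (R)-3,3-diphenyl-1-(o-tolyl)tetrahydro-1H,3H-pyrrolo[1,2-c][1,3,2]oxazaborole (20 mol %), Tf2NH (20 mol %), CH2Cl2, −78 → −20 °C
Reagents that add atoms: none
Why: Oxazaborolidinium-catalysed enantioselective Diels–Alder reaction, in which the ketone-bound catalyst places the acetyl group endo (6β,9β-acetates cis to acetyl and to the C10 methyl), the (E)-dienophile keeps C4 and C1 trans, the (E,E)-diene keeps the two acetates cis, and shielding of one enone face by the catalyst aryl group should set the absolute configuration of C5, C6, C9 and C10.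

Step 3
Reactants: 5 methyl 5β-acetyl-6β,9β-diacetoxy-10β-methylcyclohex-7-ene-10α-carboxylate
Product: 6 methyl 6β,9β-diacetoxy-10β-methyl-5β-(prop-1-en-2-yl)cyclohex-7-ene-10α-carboxylate
Conditions: Zn, CH2Br2, TiCl4, THF/CH2Cl2, 0 °C → rt
Reagents that add atoms: dibromomethane BrCBr
Why: Lombardo methylenation with a non-basic titanium methylidene should convert only the ketone (esters are inert) without epimerising C5 or eliminating the β-acetate; no new stereocentre.

Step 4
Reactants: 6 methyl 6β,9β-diacetoxy-10β-methyl-5β-(prop-1-en-2-yl)cyclohex-7-ene-10α-carboxylate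
Product: 7 methyl 6β,9β-diacetoxy-10β-methyl-5β-(3-oxoprop-1-en-2-yl)cyclohex-7-ene-10α-carboxylate
Conditions: SeO2, 1,4-dioxane, 80 °C
Reagents that add atoms: selenium dioxide O=[Se]=O
Why: Riley allylic oxidation (ene reaction, then [2,3] shift) should oxidise the isopropenyl methyl to the 2-substituted acrolein, the other allylic C–H bonds being on acetoxy-bearing carbons and deactivated; no new stereocentre.

Step 5
Reactants: 7 methyl 6β,9β-diacetoxy-10β-methyl-5β-(3-oxoprop-1-en-2-yl)cyclohex-7-ene-10α-carboxylate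
Product: 8 methyl 6β,9β-diacetoxy-5β-(3,3-diethoxyprop-1-en-2-yl)-10β-methylcyclohex-7-ene-10α-carboxylate
Conditions: HC(OEt)3, EtOH, pyridinium p-toluenesulfonate (cat.), rt
Reagents that add atoms: triethyl orthoformate CCOC(OCC)OCC; ethanol CCO
Why: Acetalisation with an orthoformate masks C15 for the base steps and deactivates the C4=C3 alkene towards the later peracid; no new stereocentre.

Step 6
Reactants: 8 methyl 6β,9β-diacetoxy-5β-(3,3-diethoxyprop-1-en-2-yl)-10β-methylcyclohex-7-ene-10α-carboxylate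
Product: 9 methyl 5β-(3,3-diethoxyprop-1-en-2-yl)-6β,9β-dihydroxy-10β-methylcyclohex-7-ene-10α-carboxylate
Conditions: K2CO3 (cat.), MeOH, 0 °C
Reagents that add atoms: none
Why: Base-catalysed transesterification (methanolysis) should remove both acetates while the neopentyl methyl ester and the acetal stay intact; configuration is retained.

Step 7
Reactants: 9 methyl 5β-(3,3-diethoxyprop-1-en-2-yl)-6β,9β-dihydroxy-10β-methylcyclohex-7-ene-10α-carboxylate
Product: 10 methyl 6β-(tert-butyldimethylsilyloxy)-5β-(3,3-diethoxyprop-1-en-2-yl)-9β-hydroxy-10β-methylcyclohex-7-ene-10α-carboxylate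
Conditions: t-BuMe2SiCl (1.05 equiv), imidazole, DMF, 0 °C
Reagents that add atoms: tert-butyl(chloro)dimethylsilane CC(C)(C)[Si](C)(C)Cl
Why: Selective silylation should occur at the C6 hydroxyl because the C9 hydroxyl is neopentyl (next to quaternary C10) and hydrogen-bonded to the ester; no new stereocentre.

Step 8
Reactants: 10 methyl 6β-(tert-butyldimethylsilyloxy)-5β-(3,3-diethoxyprop-1-en-2-yl)-9β-hydroxy-10β-methylcyclohex-7-ene-10α-carboxylate
Product: 11 methyl 6β-(tert-butyldimethylsilyloxy)-5β-(3,3-diethoxyprop-1-en-2-yl)-7β-(2-ethoxy-2-oxoethyl)-10β-methylcyclohex-8-ene-10α-carboxylate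
Conditions: MeC(OEt)3, EtCO2H (cat.), 140 °C, ethanol distilled off
Reagents that add atoms: triethyl orthoacetate CCOC(C)(OCC)OCC
Why: Johnson–Claisen rearrangement: the ketene acetal formed on the 9β-oxygen should deliver C11 suprafacially to the β face of C7 (sets C7) and move the double bond to C8=C9.

Step 9
Reactants: 11 methyl 6β-(tert-butyldimethylsilyloxy)-5β-(3,3-diethoxyprop-1-en-2-yl)-7β-(2-ethoxy-2-oxoethyl)-10β-methylcyclohex-8-ene-10α-carboxylate
Product: 14 methyl 6β-(tert-butyldimethylsilyloxy)-5β-(3,3-diethoxyprop-1-en-2-yl)-7β-(3-ethoxy-3-oxoprop-1-en-2-yl)-10β-methylcyclohex-8-ene-10α-carboxylate, via Mannich base 12 (not isolated), via ammonium iodide 13 (not isolated)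
Conditions: LiN(i-Pr)2, THF, −78 °C; CH2=NMe2+ I−, −78 → 0 °C; then MeI, MeOH, rt; then DBU, CH2Cl2, rt
Reagents that add atoms: N,N-dimethylmethyleneiminium iodide C=[N+](C)C.[I-]
Why: α-Methylenation by Mannich reaction of the only enolisable ester with the iminium salt, N-methylation and β-elimination should give the acrylate; the C11 centre is transient.

Step 10
Reactants: 14 methyl 6β-(tert-butyldimethylsilyloxy)-5β-(3,3-diethoxyprop-1-en-2-yl)-7β-(3-ethoxy-3-oxoprop-1-en-2-yl)-10β-methylcyclohex-8-ene-10α-carboxylate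
Product: 15 2-[6β-(tert-butyldimethylsilyloxy)-5β-(3,3-diethoxyprop-1-en-2-yl)-10α-(methoxycarbonyl)-10β-methylcyclohex-8-en-7β-yl]prop-2-enoic acid
Conditions: LiOH, THF/H2O, 40 °C; then aq. NaH2PO4
Reagents that add atoms: lithium hydroxide [Li+].[OH-]
Why: Saponification should be selective for the accessible acrylate ester over the quaternary, neopentyl methyl ester; no stereocentre is touched.

Step 11
Reactants: 15 2-[6β-(tert-butyldimethylsilyloxy)-5β-(3,3-diethoxyprop-1-en-2-yl)-10α-(methoxycarbonyl)-10β-methylcyclohex-8-en-7β-yl]prop-2-enoic acid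
Product: 16 2-[6β-(tert-butyldimethylsilyloxy)-10α-(2-chloroacetyl)-5β-(3,3-diethoxyprop-1-en-2-yl)-10β-methylcyclohex-8-en-7β-yl]prop-2-enoic acid
Conditions: ICH2Cl, MeLi·LiBr (excess), THF, −78 °C; aq. NH4Cl
Reagents that add atoms: chloroiodomethane ClCI
Why: Carbenoid homologation: chloromethyllithium made in situ adds to the only ester while the acid is masked as its lithium carboxylate, and the tetrahedral adduct persists at −78 °C so over-addition is avoided; no new stereocentre.

Step 12
Reactants: 16 2-[6β-(tert-butyldimethylsilyloxy)-10α-(2-chloroacetyl)-5β-(3,3-diethoxyprop-1-en-2-yl)-10β-methylcyclohex-8-en-7β-yl]prop-2-enoic acid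
Product: 18 2-[6β-(tert-butyldimethylsilyloxy)-5β-(3,3-diethoxyprop-1-en-2-yl)-10β-methyl-10α-[(2R)-oxiran-2-yl]cyclohex-8-en-7β-yl]prop-2-enoic acid, via chlorohydrin 17 (not isolated)
Conditions: (R)-1-methyl-3,3-diphenyltetrahydro-1H,3H-pyrrolo[1,2-c][1,3,2]oxazaborole (0.2 equiv), catecholborane, toluene, −78 °C; then K2CO3, MeOH, 0 °C → rt; aq. NaH2PO4
Reagents that add atoms: none
Why: CBS reduction under reagent control (quaternary C10 as the large group, CH2Cl as the small group) should give the (1R)-chlorohydrin, and 3-exo-tet Williamson closure then forms the oxirane with retention at C1.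

Step 13
Reactants: 18 2-[6β-(tert-butyldimethylsilyloxy)-5β-(3,3-diethoxyprop-1-en-2-yl)-10β-methyl-10α-[(2R)-oxiran-2-yl]cyclohex-8-en-7β-yl]prop-2-enoic acid
Product: 20 (1R)-6β-(tert-butyldimethylsilyloxy)-15,15-diethoxy-1,2-epoxy-9α-hydroxyelema-3,11(13)-dien-8β,12-olide, via epoxy acid 19 (not isolated)
Conditions: m-CPBA (1.1 equiv), CH2Cl2, 0 °C → rt
Reagents that add atoms: 3-chloroperoxybenzoic acid OOC(=O)c1cccc(Cl)c1
Why: The peracid should epoxidise only the electron-rich cis-disubstituted C8=C9 bond, and from the α face because the β face is screened by the C7 side chain and the pseudo-axial C10 methyl, giving epoxy acid 19; the C12 carboxyl, held on the β face 1,3 to C8, then opens the protonated epoxide by intramolecular SN2 attack at C8 with inversion. The closest known reaction type is hydroxylactonisation of γ,δ-unsaturated acids through their epoxides, the oxygen counterpart of iodolactonisation. The γ-lactone closes in the 5-exo-tet mode (attack at C9 would be 6-endo at a neopentyl carbon) and the anti opening is the trans-diaxial one. C8 (β-oxygen, necessarily cis to C7) is controlled by this inversion, and C9 (α-hydroxyl) by the face of epoxidation. The step needs chemoselectivity among the C=C bonds and survival of the terminal oxirane and the acetal; this should be secured by the electron-poor character of the acrylic acid and of the acetal-bearing C4=C3 alkene, by the oxirane lying para and on the opposite face to the carboxyl, and by the anhydrous, weakly acidic medium.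

Step 14
Reactants: 20 (1R)-6β-(tert-butyldimethylsilyloxy)-15,15-diethoxy-1,2-epoxy-9α-hydroxyelema-3,11(13)-dien-8β,12-olide; 21 angelic acid ((Z)-2-methylbut-2-enoic acid)
Product: 22 (1R)-9α-(angeloyloxy)-6β-(tert-butyldimethylsilyloxy)-15,15-diethoxy-1,2-epoxyelema-3,11(13)-dien-8β,12-olide
Conditions: 21 (1.5 equiv), 2,4,6-trichlorobenzoyl chloride, Et3N, toluene, rt; then 20, DMAP, 80 °C
Reagents that add atoms: none
Why: Yamaguchi esterification through the mixed anhydride should acylate the only free hydroxyl (C9, the C6 oxygen still being silylated) at a temperature at which the (Z)-geometry of the angelate is retained; no ring stereocentre is touched.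

Step 15
Reactants: 22 (1R)-9α-(angeloyloxy)-6β-(tert-butyldimethylsilyloxy)-15,15-diethoxy-1,2-epoxyelema-3,11(13)-dien-8β,12-olide
Product: 23 (1R)-9α-(angeloyloxy)-15,15-diethoxy-1,2-epoxy-6β-hydroxyelema-3,11(13)-dien-8β,12-olide
Conditions: Bu4NF, AcOH (1:1), THF, 0 °C → rt
Reagents that add atoms: none
Why: Fluoride desilylation buffered with acetic acid should free the C6 hydroxyl without Michael addition to the α-methylene lactone, oxirane opening, ester cleavage or base-induced translactonisation, and the C9 angelate lies 1,4 to C6 so it cannot migrate; configuration is retained.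

Step 16
Reactants: 23 (1R)-9α-(angeloyloxy)-15,15-diethoxy-1,2-epoxy-6β-hydroxyelema-3,11(13)-dien-8β,12-olide; 21 angelic acid ((Z)-2-methylbut-2-enoic acid)
Product: 24 (1R)-6β,9α-bis(angeloyloxy)-15,15-diethoxy-1,2-epoxyelema-3,11(13)-dien-8β,12-olide
Conditions: 21 (1.5 equiv), 2,4,6-trichlorobenzoyl chloride, Et3N, toluene, rt; then 23, DMAP, 80 °C
Reagents that add atoms: none
Why: A second Yamaguchi esterification through the mixed anhydride should acylate the remaining hindered C6 hydroxyl with retention of the (Z)-geometry, leaving the lactone, the oxirane and the C9 angelate untouched; no ring stereocentre is touched.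

Step 17
Reactants: 24 (1R)-6β,9α-bis(angeloyloxy)-15,15-diethoxy-1,2-epoxyelema-3,11(13)-dien-8β,12-olide
Product: 25 (1R)-6β,9α-bis(angeloyloxy)-1,2-epoxy-15-oxoelema-3,11(13)-dien-8β,12-olide (CNP0291490.2)
Conditions: pyridinium p-toluenesulfonate (cat.), acetone/H2O, rt
Reagents that add atoms: water O
Why: Mild acid hydrolysis of the allylic diethyl acetal should unmask the enal faster than the monosubstituted oxirane, the angelates or the lactone react; no stereocentre is touched.

## Compound list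

1 | methyl pyruvate | CC(=O)C(=O)OC | starting material
2 | 1-(triphenyl-λ5-phosphanylidene)propan-2-one | CC(=O)C=P(c1ccccc1)(c1ccccc1)c1ccccc1 | starting material
3 | methyl (E)-2-methyl-4-oxopent-2-enoate | CC(=O)/C=C(C)/C(=O)OC | intermediate
4 | (1E,3E)-buta-1,3-diene-1,4-diyl diacetate | CC(=O)O/C=C/C=C/OC(C)=O | starting material
5 | methyl 5β-acetyl-6β,9β-diacetoxy-10β-methylcyclohex-7-ene-10α-carboxylate | C[C@@]1(C(=O)OC)[C@@H](OC(C)=O)C=C[C@@H](OC(C)=O)[C@H]1C(C)=O | intermediate
6 | methyl 6β,9β-diacetoxy-10β-methyl-5β-(prop-1-en-2-yl)cyclohex-7-ene-10α-carboxylate | C[C@@]1(C(=O)OC)[C@@H](OC(C)=O)C=C[C@@H](OC(C)=O)[C@H]1C(C)=C | intermediate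
7 | methyl 6β,9β-diacetoxy-10β-methyl-5β-(3-oxoprop-1-en-2-yl)cyclohex-7-ene-10α-carboxylate | C[C@@]1(C(=O)OC)[C@@H](OC(C)=O)C=C[C@@H](OC(C)=O)[C@H]1C(=C)C=O | intermediate
8 | methyl 6β,9β-diacetoxy-5β-(3,3-diethoxyprop-1-en-2-yl)-10β-methylcyclohex-7-ene-10α-carboxylate | C[C@@]1(C(=O)OC)[C@@H](OC(C)=O)C=C[C@@H](OC(C)=O)[C@H]1C(=C)C(OCC)OCC | intermediate
9 | methyl 5β-(3,3-diethoxyprop-1-en-2-yl)-6β,9β-dihydroxy-10β-methylcyclohex-7-ene-10α-carboxylate | C[C@@]1(C(=O)OC)[C@@H](O)C=C[C@@H](O)[C@H]1C(=C)C(OCC)OCC | intermediate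
10 | methyl 6β-(tert-butyldimethylsilyloxy)-5β-(3,3-diethoxyprop-1-en-2-yl)-9β-hydroxy-10β-methylcyclohex-7-ene-10α-carboxylate | C[C@@]1(C(=O)OC)[C@@H](O)C=C[C@@H](O[Si](C)(C)C(C)(C)C)[C@H]1C(=C)C(OCC)OCC | intermediate
11 | methyl 6β-(tert-butyldimethylsilyloxy)-5β-(3,3-diethoxyprop-1-en-2-yl)-7β-(2-ethoxy-2-oxoethyl)-10β-methylcyclohex-8-ene-10α-carboxylate | C[C@@]1(C(=O)OC)C=C[C@@H](CC(=O)OCC)[C@@H](O[Si](C)(C)C(C)(C)C)[C@H]1C(=C)C(OCC)OCC | intermediate
12 | Mannich base: 7β-[3-(dimethylamino)-1-ethoxy-1-oxopropan-2-yl] analogue of 11 (C11 epimers) | C[C@@]1(C(=O)OC)C=C[C@@H](C(CN(C)C)C(=O)OCC)[C@@H](O[Si](C)(C)C(C)(C)C)[C@H]1C(=C)C(OCC)OCC | intermediate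
13 | trimethylammonium iodide of 12 | C[C@@]1(C(=O)OC)C=C[C@@H](C(C[N+](C)(C)C)C(=O)OCC)[C@@H](O[Si](C)(C)C(C)(C)C)[C@H]1C(=C)C(OCC)OCC.[I-] | intermediate
14 | methyl 6β-(tert-butyldimethylsilyloxy)-5β-(3,3-diethoxyprop-1-en-2-yl)-7β-(3-ethoxy-3-oxoprop-1-en-2-yl)-10β-methylcyclohex-8-ene-10α-carboxylate | C[C@@]1(C(=O)OC)C=C[C@@H](C(=C)C(=O)OCC)[C@@H](O[Si](C)(C)C(C)(C)C)[C@H]1C(=C)C(OCC)OCC | intermediate
15 | 2-[6β-(tert-butyldimethylsilyloxy)-5β-(3,3-diethoxyprop-1-en-2-yl)-10α-(methoxycarbonyl)-10β-methylcyclohex-8-en-7β-yl]prop-2-enoic acid | C[C@@]1(C(=O)OC)C=C[C@@H](C(=C)C(=O)O)[C@@H](O[Si](C)(C)C(C)(C)C)[C@H]1C(=C)C(OCC)OCC | intermediate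
16 | 2-[6β-(tert-butyldimethylsilyloxy)-10α-(2-chloroacetyl)-5β-(3,3-diethoxyprop-1-en-2-yl)-10β-methylcyclohex-8-en-7β-yl]prop-2-enoic acid | C[C@@]1(C(=O)CCl)C=C[C@@H](C(=C)C(=O)O)[C@@H](O[Si](C)(C)C(C)(C)C)[C@H]1C(=C)C(OCC)OCC | intermediate
17 | 10α-[(1R)-2-chloro-1-hydroxyethyl] analogue of 16 (chlorohydrin) | C[C@@]1([C@@H](O)CCl)C=C[C@@H](C(=C)C(=O)O)[C@@H](O[Si](C)(C)C(C)(C)C)[C@H]1C(=C)C(OCC)OCC | intermediate
18 | 2-[6β-(tert-butyldimethylsilyloxy)-5β-(3,3-diethoxyprop-1-en-2-yl)-10β-methyl-10α-[(2R)-oxiran-2-yl]cyclohex-8-en-7β-yl]prop-2-enoic acid | C[C@@]1([C@@H]2CO2)C=C[C@@H](C(=C)C(=O)O)[C@@H](O[Si](C)(C)C(C)(C)C)[C@H]1C(=C)C(OCC)OCC | intermediate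
19 | 8α,9α-epoxide of 18 (epoxy acid) | C[C@@]1([C@@H]2CO2)[C@@H]3O[C@@H]3[C@@H](C(=C)C(=O)O)[C@@H](O[Si](C)(C)C(C)(C)C)[C@H]1C(=C)C(OCC)OCC | intermediate
20 | (1R)-6β-(tert-butyldimethylsilyloxy)-15,15-diethoxy-1,2-epoxy-9α-hydroxyelema-3,11(13)-dien-8β,12-olide | C=C1C(=O)O[C@H]2[C@@H]1[C@@H](O[Si](C)(C)C(C)(C)C)[C@@H](C(=C)C(OCC)OCC)[C@](C)([C@@H]1CO1)[C@@H]2O | intermediate
21 | angelic acid ((Z)-2-methylbut-2-enoic acid) | C/C=C(/C)C(=O)O | starting material
22 | (1R)-9α-(angeloyloxy)-6β-(tert-butyldimethylsilyloxy)-15,15-diethoxy-1,2-epoxyelema-3,11(13)-dien-8β,12-olide | C=C1C(=O)O[C@H]2[C@@H]1[C@@H](O[Si](C)(C)C(C)(C)C)[C@@H](C(=C)C(OCC)OCC)[C@](C)([C@@H]1CO1)[C@@H]2OC(=O)/C(C)=C\C | intermediate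
23 | (1R)-9α-(angeloyloxy)-15,15-diethoxy-1,2-epoxy-6β-hydroxyelema-3,11(13)-dien-8β,12-olide | C=C1C(=O)O[C@H]2[C@@H]1[C@@H](O)[C@@H](C(=C)C(OCC)OCC)[C@](C)([C@@H]1CO1)[C@@H]2OC(=O)/C(C)=C\C | intermediate
24 | (1R)-6β,9α-bis(angeloyloxy)-15,15-diethoxy-1,2-epoxyelema-3,11(13)-dien-8β,12-olide | C=C1C(=O)O[C@H]2[C@@H]1[C@@H](OC(=O)/C(C)=C\C)[C@@H](C(=C)C(OCC)OCC)[C@](C)([C@@H]1CO1)[C@@H]2OC(=O)/C(C)=C\C | intermediate
25 | (1R)-6β,9α-bis(angeloyloxy)-1,2-epoxy-15-oxoelema-3,11(13)-dien-8β,12-olide (CNP0291490.2) | C=C1C(=O)O[C@H]2[C@@H]1[C@@H](OC(=O)/C(C)=C\C)[C@@H](C(=C)C=O)[C@](C)([C@@H]1CO1)[C@@H]2OC(=O)/C(C)=C\C | target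

## Step count and risks

Total step count: 17. Longest linear sequence: 17 steps (1 → 25).

Steps most likely to fail:

1. **Step 2 (Diels–Alder reaction).** The trisubstituted dienophile may be activated too little at a temperature the diene tolerates, the acetyl-endo preference may erode, the enantiofacial discrimination may be poor or of the opposite sense, or the acid catalyst may induce loss of acetic acid from the adduct. Fallback, setting out from 3 and 4 and coming back at 5: thermal cycloaddition (toluene, 110 °C, sealed tube, radical inhibitor) should give 5 together with its enantiomer, ent-adduct F1. Reduction of the methyl ketone of this racemate under reagent control ((S)-1-methyl-3,3-diphenyltetrahydro-1H,3H-pyrrolo[1,2-c][1,3,2]oxazaborole, BH3·SMe2, −20 °C) should convert 5 into the (1R)-hydroxyethyl compound F2 and F1 into the diastereomeric (1R)-hydroxyethyl compound F3. These should be separable by chromatography. Dess–Martin oxidation of F2 should return enantiopure 5.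

2. **Step 11 (carbenoid homologation of the neopentyl ester).** The thermally labile chloromethyllithium may decompose faster than it adds to the hindered ester, or it may be consumed at the carboxylate or acrylate. Fallback, setting out from 15 and coming back at 16: the ester is acylated onto the thermally robust dimethylsulfoxonium methylide (Me3S(O)I, KOt-Bu, THF, reflux; 15 as its potassium carboxylate) to give the β-keto sulfoxonium ylide F4. Treatment with LiCl and MeSO3H (THF, 60 °C) should then replace the sulfoxonium group by chloride to give 16.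

3. **Step 16 (angeloylation of the C6 hydroxyl).** Acylation of this hydroxyl, flanked on its own face by the C5 and C7 substituents, may stay incomplete, the forcing conditions may isomerise the new or the existing (Z)-acyl group to the (E)-isomer, or DMAP may induce migration of the lactone to the free C6 hydroxyl. Fallback, setting out from 23 and coming back at 24: the hydroxyl is acylated under mild conditions through a reactive phosphonoketene (2-[bis(2,2,2-trifluoroethoxy)phosphoryl]propanoic acid, N,N′-diisopropylcarbodiimide, DMAP, CH2Cl2, rt) to give the phosphonopropanoate F5. A (Z)-selective Still–Gennari olefination with acetaldehyde (KN(SiMe3)2, 18-crown-6, THF, −78 °C) should then build the angelate double bond and give 24.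

Further compounds
F1 | step 2 | ent-5, methyl 5α-acetyl-6α,9α-diacetoxy-10α-methylcyclohex-7-ene-10β-carboxylate | C[C@]1(C(=O)OC)[C@H](OC(C)=O)C=C[C@H](OC(C)=O)[C@@H]1C(C)=O
F2 | step 2 | methyl 6β,9β-diacetoxy-5β-[(1R)-1-hydroxyethyl]-10β-methylcyclohex-7-ene-10α-carboxylate | C[C@@]1(C(=O)OC)[C@@H](OC(C)=O)C=C[C@@H](OC(C)=O)[C@H]1[C@@H](C)O
F3 | step 2 | methyl 6α,9α-diacetoxy-5α-[(1R)-1-hydroxyethyl]-10α-methylcyclohex-7-ene-10β-carboxylate | C[C@]1(C(=O)OC)[C@H](OC(C)=O)C=C[C@H](OC(C)=O)[C@@H]1[C@@H](C)O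
F4 | step 11 | 2-[6β-(tert-butyldimethylsilyloxy)-5β-(3,3-diethoxyprop-1-en-2-yl)-10α-[2-(dimethyloxo-λ6-sulfanylidene)acetyl]-10β-methylcyclohex-8-en-7β-yl]prop-2-enoic acid | C[C@@]1(C(=O)C=S(C)(C)=O)C=C[C@@H](C(=C)C(=O)O)[C@@H](O[Si](C)(C)C(C)(C)C)[C@H]1C(=C)C(OCC)OCC
F5 | step 16 | (1R)-9α-(angeloyloxy)-6β-{2-[bis(2,2,2-trifluoroethoxy)phosphoryl]propanoyloxy}-15,15-diethoxy-1,2-epoxyelema-3,11(13)-dien-8β,12-olide | C=C1C(=O)O[C@H]2[C@@H]1[C@@H](OC(=O)C(C)P(=O)(OCC(F)(F)F)OCC(F)(F)F)[C@@H](C(=C)C(OCC)OCC)[C@](C)([C@@H]1CO1)[C@@H]2OC(=O)/C(C)=C\C
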